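**Strategy.** The congested C1–C1' biaryl bond is not made by coupling. Instead, ring C is grown on a two-carbon alkyne already seated at C1, between the C2 oxygen and the peri C8 methoxy group. The two ring C methoxy groups sit side by side on C3' and C4', so carbons C2'–C5' map onto symmetric 2,3-dimethoxybutadiene. One cobalt-catalysed (4+2) cycloaddition forms C1'–C2' and C5'–C6', closes ring C as a 1,4-cyclohexadiene and places both methoxy groups without any regiochemical question. The precursor is 1-ethynylnaphthalene 12, made from naphthalene-2,7-diol. It carries C2–OMOM (later the director for C3 formylation), C7–OBn and C8–OMe.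

Key step: step 10

Assumption: the target has no stereocentre and the C1–C1' axis (only hydrogens ortho on ring C) is taken as freely rotating; from compound 8 onward locants are those of the target, while compounds 1–7 use the locants of their own names (their C1, C2 and C7 become C8, C7 and C2).

Step 1
Reactants: 1 naphthalene-2,7-diol
Product: 2 2,7-dihydroxynaphthalene-1-carbaldehyde
Conditions: MgCl2, Et3N, (CH2O)n, MeCN, reflux; 1 M HCl work-up
Reagents that add atoms: formaldehyde (from paraformaldehyde), C=O
Why: Casnati–Skattebøl ortho-formylation: the magnesium naphthoxide hands formaldehyde only to a carbon next to its oxygen, the α-carbon C1 is far more nucleophilic than the β-carbon C3, a second formaldehyde oxidises the hydroxymethyl stage by hydride transfer, and the chelated, deactivated product with its peri-blocked C8 should resist a second formylation.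

Step 2
Reactants: 2 2,7-dihydroxynaphthalene-1-carbaldehyde
Product: 3 2-hydroxy-7-[(triisopropylsilyl)oxy]naphthalene-1-carbaldehyde
Conditions: TIPSCl (1.05 equiv), imidazole, DMF, 0 °C → rt
Reagents that add atoms: chlorotriisopropylsilane (TIPSCl), CC(C)[Si](Cl)(C(C)C)C(C)C
Why: Chemoselective silyl ether formation: the C2 hydroxyl is locked in a hydrogen bond to the adjacent aldehyde and shielded by it, so the bulky chlorosilane should take the free C7 hydroxyl, and TIPS is preferred to smaller silyl groups because an aryl silyl ether has to outlast two carbonate-mediated alkylations.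

Step 3
Reactants: 3 2-hydroxy-7-[(triisopropylsilyl)oxy]naphthalene-1-carbaldehyde
Product: 4 2-(benzyloxy)-7-[(triisopropylsilyl)oxy]naphthalene-1-carbaldehyde
Conditions: BnBr, K2CO3, dry DMF, rt
Reagents that add atoms: benzyl bromide, BrCc1ccccc1
Why: Williamson ether synthesis: carbonate breaks the hydrogen bond by deprotonation and the reactive benzylic bromide alkylates the naphthoxide already at room temperature, mild enough in dry DMF for the TIPS ether.

Step 4
Reactants: 4 2-(benzyloxy)-7-[(triisopropylsilyl)oxy]naphthalene-1-carbaldehyde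
Product: 6 2-(benzyloxy)-7-[(triisopropylsilyl)oxy]naphthalen-1-ol, via aryl formate 5 (not isolated)
Conditions: mCPBA, CH2Cl2, 0 °C → rt; reductive wash (aq. Na2S2O3); crude formate: Et3N (cat.), MeOH, rt
Reagents that add atoms: 3-chloroperoxybenzoic acid (mCPBA), O=C(OO)c1cccc(Cl)c1
Why: Baeyer–Villiger (Dakin-type) oxidation: in the Criegee adduct of this ortho-alkoxy aldehyde the electron-rich naphthyl group migrates in preference to hydride, surplus peracid is destroyed before the oxidation-prone naphthol is unveiled, and amine-catalysed transesterification removes the very labile formate without touching the TIPS ether.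

Step 5
Reactants: 6 2-(benzyloxy)-7-[(triisopropylsilyl)oxy]naphthalen-1-ol
Product: 7 {[7-(benzyloxy)-8-methoxynaphthalen-2-yl]oxy}triisopropylsilane
Conditions: MeI, K2CO3, DMF, rt, argon
Reagents that add atoms: iodomethane, CI
Why: Williamson O-methylation of the only free hydroxyl, run under argon directly after step 4 because the 2-alkoxy-1-naphthol is air-sensitive; the neighbouring benzyl group cannot migrate, so the oxygen pattern stays fixed.

Step 6
Reactants: 7 {[7-(benzyloxy)-8-methoxynaphthalen-2-yl]oxy}triisopropylsilane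
Product: 8 7-(benzyloxy)-8-methoxynaphthalen-2-ol
Conditions: TBAF, AcOH, THF, 0 °C
Reagents that add atoms: none
Why: Fluoride-mediated desilylation driven by Si–F bond formation, buffered with acetic acid so that the electron-rich naphthoxide is protonated at once; benzyl and methyl ethers are inert.

Step 7
Reactants: 8 7-(benzyloxy)-8-methoxynaphthalen-2-ol
Product: 9 7-(benzyloxy)-2-hydroxy-8-methoxynaphthalene-1-carbaldehyde
Conditions: MgCl2, Et3N, (CH2O)n, MeCN, reflux; 1 M HCl work-up
Reagents that add atoms: formaldehyde (from paraformaldehyde), C=O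
Why: Casnati–Skattebøl ortho-formylation again: delivery through the magnesium naphthoxide confines attack to C1 or C3 and keeps the alkoxy-activated C5 and C6 out of play, and α-attack at C1 leaves the sextet of the other ring intact, an electronic bias expected to outweigh the peri contact to the C8 methoxy group.

Step 8
Reactants: 9 7-(benzyloxy)-2-hydroxy-8-methoxynaphthalene-1-carbaldehyde
Product: 10 7-(benzyloxy)-8-methoxy-2-(methoxymethoxy)naphthalene-1-carbaldehyde
Conditions: MOMCl, i-Pr2NEt, CH2Cl2, 0 °C → rt
Reagents that add atoms: chloromethyl methyl ether (MOMCl), COCCl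
Why: MOM ether formation by O-alkylation with the highly reactive chloromethyl ether and a hindered amine base, standard for hydrogen-bonded ortho-hydroxy aldehydes; the group masks the phenol for the basic and organometallic steps and later directs lithiation.

Step 9
Reactants: 10 7-(benzyloxy)-8-methoxy-2-(methoxymethoxy)naphthalene-1-carbaldehyde; 11 dimethyl (1-diazo-2-oxopropyl)phosphonate
Product: 12 7-(benzyloxy)-1-ethynyl-8-methoxy-2-(methoxymethoxy)naphthalene
Conditions: K2CO3, MeOH/THF, rt
Reagents that add atoms: none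
Why: Ohira–Bestmann modification of the Seyferth–Gilbert homologation: methanolysis of 11 releases the diazomethylphosphonate anion, whose Horner–Wadsworth–Emmons-type addition to the non-enolisable aldehyde gives a diazoalkene that loses N2 and undergoes a 1,2-hydride shift to the terminal alkyne under conditions harmless to MOM, benzyl and methyl ethers.

Step 10
Reactants: 12 7-(benzyloxy)-1-ethynyl-8-methoxy-2-(methoxymethoxy)naphthalene; 13 2,3-dimethoxybuta-1,3-diene
Product: 14 7-(benzyloxy)-1-(4,5-dimethoxycyclohexa-1,4-dien-1-yl)-8-methoxy-2-(methoxymethoxy)naphthalene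
Conditions: CoBr2(dppe) (10 mol %), Zn (20 mol %), ZnI2 (20 mol %), 13 (3 equiv), dry CH2Cl2, rt; filtration through basic Al2O3
Reagents that add atoms: none
Why: Zn reduces CoBr2(dppe) to a monovalent cobalt species and ZnI2 abstracts its halide; the resulting cationic cobalt centre binds diene 13 in the s-cis form together with the C≡C bond of 12, couples them oxidatively to a trivalent cobalt allyl–vinyl metallacycle and releases the 1,4-diene by reductive elimination. The closest known reaction type is the cobalt-catalysed formal Diels–Alder reaction of unactivated terminal and aryl alkynes with 2,3-disubstituted or oxygenated butadienes, which has also served with ortho-substituted arylalkynes as an entry to hindered biaryls. Ring C closes in intermolecular (4+2) mode, the alkyne supplying C1' and C6' and the diene C2'–C5', with new bonds C1'–C2' and C5'–C6'. No stereocentre is created. The step needs chemoselectivity for cross-cycloaddition over alkyne cyclotrimerisation and diene oligomerisation, which is served by excess 13, the chelating diphosphine in non-coordinating CH2Cl2 and the bulk of C2–OMOM and peri C8–OMe that hinders assembly of several alkynes on one cobalt, whereas regioselectivity is no issue because 13 is symmetric. The aryl, MOM and benzyl ethers offer the catalyst nothing to engage, and strictly dry conditions plus the basic filtration protect the acid-labile bis(enol ether).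

Step 11
Reactants: 14 7-(benzyloxy)-1-(4,5-dimethoxycyclohexa-1,4-dien-1-yl)-8-methoxy-2-(methoxymethoxy)naphthalene
Product: 15 7-(benzyloxy)-1-(3,4-dimethoxyphenyl)-8-methoxy-2-(methoxymethoxy)naphthalene
Conditions: DDQ (1.05 equiv), toluene, 0 °C → rt
Reagents that add atoms: none
Why: Dehydrogenative aromatisation: DDQ abstracts hydride from a doubly allylic CH2 of the very electron-rich bis(enol ether) diene and proton loss gives the 3,4-dimethoxyphenyl ring, a process much faster than any attack of one equivalent of DDQ on the plain benzyl or MOM ether.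

Step 12
Reactants: 15 7-(benzyloxy)-1-(3,4-dimethoxyphenyl)-8-methoxy-2-(methoxymethoxy)naphthalene
Product: 18 6-(benzyloxy)-4-(3,4-dimethoxyphenyl)-3-hydroxy-5-methoxynaphthalene-2-carbaldehyde, via C3-aryllithium 16 (not isolated), via MOM-protected aldehyde 17 (not isolated)
Conditions: n-BuLi, TMEDA, THF, −78 → 0 °C; DMF, −78 °C → rt; then 3 M HCl, MeOH, 45 °C
Reagents that add atoms: N,N-dimethylformamide, CN(C)C=O
Why: Directed ortho-metalation: the MOM oxygens pre-coordinate n-BuLi and, with C1 blocked by ring C, the only flanking C–H is C3–H, which should outcompete the weaker methoxy- and benzyloxy-directed sites and, at or below 0 °C with n-BuLi, the benzylic CH2, after which DMF traps the aryllithium and the acidic methanolic finish cleaves the MOM acetal without touching the benzyl or methyl ethers.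

Step 13
Reactants: 18 6-(benzyloxy)-4-(3,4-dimethoxyphenyl)-3-hydroxy-5-methoxynaphthalene-2-carbaldehyde
Product: 19 vitrofolal B, 4-(3,4-dimethoxyphenyl)-3,6-dihydroxy-5-methoxynaphthalene-2-carbaldehyde
Conditions: BCl3 (3 equiv), pentamethylbenzene (4 equiv), CH2Cl2, −78 °C; aqueous quench
Reagents that add atoms: none
Why: Lewis-acid debenzylation with a non-basic cation scavenger: BCl3 ionises the benzyl–oxygen bond at −78 °C, pentamethylbenzene captures the benzyl cation by Friedel–Crafts alkylation before it can attack the electron-rich rings, and at this temperature the aldehyde and the three methyl ethers, none of which is ortho to the carbonyl, should persist.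

Compound list
1 | naphthalene-2,7-diol | Oc1ccc2ccc(O)cc2c1 | starting material
2 | 2,7-dihydroxynaphthalene-1-carbaldehyde | O=Cc1c(O)ccc2ccc(O)cc12 | intermediate
3 | 2-hydroxy-7-[(triisopropylsilyl)oxy]naphthalene-1-carbaldehyde | O=Cc1c(O)ccc2ccc(O[Si](C(C)C)(C(C)C)C(C)C)cc12 | intermediate
4 | 2-(benzyloxy)-7-[(triisopropylsilyl)oxy]naphthalene-1-carbaldehyde | O=Cc1c(OCc3ccccc3)ccc2ccc(O[Si](C(C)C)(C(C)C)C(C)C)cc12 | intermediate
5 | 2-(benzyloxy)-7-[(triisopropylsilyl)oxy]naphthalen-1-yl formate | O=COc1c(OCc3ccccc3)ccc2ccc(O[Si](C(C)C)(C(C)C)C(C)C)cc12 | intermediate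
6 | 2-(benzyloxy)-7-[(triisopropylsilyl)oxy]naphthalen-1-ol | Oc1c(OCc3ccccc3)ccc2ccc(O[Si](C(C)C)(C(C)C)C(C)C)cc12 | intermediate
7 | {[7-(benzyloxy)-8-methoxynaphthalen-2-yl]oxy}triisopropylsilane | COc1c(OCc3ccccc3)ccc2ccc(O[Si](C(C)C)(C(C)C)C(C)C)cc12 | intermediate
8 | 7-(benzyloxy)-8-methoxynaphthalen-2-ol | COc1c(OCc3ccccc3)ccc2ccc(O)cc12 | intermediate
9 | 7-(benzyloxy)-2-hydroxy-8-methoxynaphthalene-1-carbaldehyde | COc1c(OCc3ccccc3)ccc2ccc(O)c(C=O)c12 | intermediate
10 | 7-(benzyloxy)-8-methoxy-2-(methoxymethoxy)naphthalene-1-carbaldehyde | COCOc1ccc2ccc(OCc3ccccc3)c(OC)c2c1C=O | intermediate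
11 | dimethyl (1-diazo-2-oxopropyl)phosphonate | CC(=O)C(=[N+]=[N-])P(=O)(OC)OC | starting material
12 | 7-(benzyloxy)-1-ethynyl-8-methoxy-2-(methoxymethoxy)naphthalene | C#Cc1c(OCOC)ccc2ccc(OCc3ccccc3)c(OC)c12 | intermediate
13 | 2,3-dimethoxybuta-1,3-diene | C=C(OC)C(OC)=C | starting material
14 | 7-(benzyloxy)-1-(4,5-dimethoxycyclohexa-1,4-dien-1-yl)-8-methoxy-2-(methoxymethoxy)naphthalene | COCOc1ccc2ccc(OCc3ccccc3)c(OC)c2c1C1=CCC(OC)=C(OC)C1 | intermediate
15 | 7-(benzyloxy)-1-(3,4-dimethoxyphenyl)-8-methoxy-2-(methoxymethoxy)naphthalene | COCOc1ccc2ccc(OCc3ccccc3)c(OC)c2c1-c1ccc(OC)c(OC)c1 | intermediate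
16 | [6-(benzyloxy)-4-(3,4-dimethoxyphenyl)-5-methoxy-3-(methoxymethoxy)naphthalen-2-yl]lithium | COCOc1c([Li])cc2ccc(OCc3ccccc3)c(OC)c2c1-c1ccc(OC)c(OC)c1 | intermediate
17 | 6-(benzyloxy)-4-(3,4-dimethoxyphenyl)-5-methoxy-3-(methoxymethoxy)naphthalene-2-carbaldehyde | COCOc1c(C=O)cc2ccc(OCc3ccccc3)c(OC)c2c1-c1ccc(OC)c(OC)c1 | intermediate
18 | 6-(benzyloxy)-4-(3,4-dimethoxyphenyl)-3-hydroxy-5-methoxynaphthalene-2-carbaldehyde | Oc1c(C=O)cc2ccc(OCc3ccccc3)c(OC)c2c1-c1ccc(OC)c(OC)c1 | intermediate
19 | vitrofolal B, 4-(3,4-dimethoxyphenyl)-3,6-dihydroxy-5-methoxynaphthalene-2-carbaldehyde | COc1ccc(-c2c(O)c(C=O)cc3ccc(O)c(OC)c23)cc1OC | target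

Total step count: 13. Longest linear sequence: 13 steps (1 → 19); 11 and 13 are purchased.

Steps most likely to fail

1. Step 10. The alkyne carbon next to the crowded C1 may engage the cobalt centre too slowly. Alkyne cyclotrimerisation or ZnI2-induced oligomerisation of the enol-ether diene could then take over. The fallback gives up the cycloaddition for a direct cross-coupling and sets out from naphthol 8. Iodination at C1 (NIS, MeCN, 0 °C) should give 7-(benzyloxy)-1-iodo-8-methoxynaphthalen-2-ol F1. MOMCl and i-Pr2NEt then give 7-(benzyloxy)-1-iodo-8-methoxy-2-(methoxymethoxy)naphthalene F2. Suzuki–Miyaura coupling of F2 with (3,4-dimethoxyphenyl)boronic acid, which has no ortho substituent (Pd(OAc)2, SPhos, K3PO4, toluene/H2O, 100 °C), comes back to the route at biaryl 15.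

2. Step 7. C–C bond formation at the peri-crowded C1 may be sluggish. The hydroxymethyl stage may also collapse to a quinone methide that condenses with a second naphthol. The fallback replaces electrophilic formylation by halogenation and halogen–metal exchange, again starting from 8. NBS (MeCN, 0 °C) should give 7-(benzyloxy)-1-bromo-8-methoxynaphthalen-2-ol F3. MOMCl and i-Pr2NEt give 7-(benzyloxy)-1-bromo-8-methoxy-2-(methoxymethoxy)naphthalene F4. Bromine–lithium exchange (n-BuLi, THF, −78 °C) is far faster than any deprotonation and gives [7-(benzyloxy)-8-methoxy-2-(methoxymethoxy)naphthalen-1-yl]lithium F5. A DMF quench then rejoins the route at aldehyde 10.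

3. Step 12. Deprotonation of the benzylic CH2 of the C7 ether, followed by Wittig-type rearrangement, may compete with C3 lithiation. Metalation next to a methoxy group could likewise erode site selectivity. The fallback removes the acidic benzylic site before the metalation and sets out from 15.
   - Hydrogenolysis (H2, Pd/C, EtOAc; no aldehyde is present yet) should give 8-(3,4-dimethoxyphenyl)-1-methoxy-7-(methoxymethoxy)naphthalen-2-ol F6.
   - TIPSCl and imidazole give the non-directing, C6-shielding silyl ether {[8-(3,4-dimethoxyphenyl)-1-methoxy-7-(methoxymethoxy)naphthalen-2-yl]oxy}triisopropylsilane F7.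
   - n-BuLi/TMEDA gives [4-(3,4-dimethoxyphenyl)-5-methoxy-3-(methoxymethoxy)-6-[(triisopropylsilyl)oxy]naphthalen-2-yl]lithium F8.
   - DMF gives 4-(3,4-dimethoxyphenyl)-5-methoxy-3-(methoxymethoxy)-6-[(triisopropylsilyl)oxy]naphthalene-2-carbaldehyde F9.
   - TBAF/AcOH gives 4-(3,4-dimethoxyphenyl)-6-hydroxy-5-methoxy-3-(methoxymethoxy)naphthalene-2-carbaldehyde F10.
   - HCl in MeOH then comes back to the route at target 19, so BCl3 is no longer needed.

Further compounds
F1 | step 10 | 7-(benzyloxy)-1-iodo-8-methoxynaphthalen-2-ol | COc1c(OCc3ccccc3)ccc2ccc(O)c(I)c12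
F2 | step 10 | 7-(benzyloxy)-1-iodo-8-methoxy-2-(methoxymethoxy)naphthalene | COCOc1ccc2ccc(OCc3ccccc3)c(OC)c2c1I
F3 | step 7 | 7-(benzyloxy)-1-bromo-8-methoxynaphthalen-2-ol | COc1c(OCc3ccccc3)ccc2ccc(O)c(Br)c12
F4 | step 7 | 7-(benzyloxy)-1-bromo-8-methoxy-2-(methoxymethoxy)naphthalene | COCOc1ccc2ccc(OCc3ccccc3)c(OC)c2c1Br
F5 | step 7 | [7-(benzyloxy)-8-methoxy-2-(methoxymethoxy)naphthalen-1-yl]lithium | COCOc1ccc2ccc(OCc3ccccc3)c(OC)c2c1[Li]
F6 | step 12 | 8-(3,4-dimethoxyphenyl)-1-methoxy-7-(methoxymethoxy)naphthalen-2-ol | COCOc1ccc2ccc(O)c(OC)c2c1-c1ccc(OC)c(OC)c1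
F7 | step 12 | {[8-(3,4-dimethoxyphenyl)-1-methoxy-7-(methoxymethoxy)naphthalen-2-yl]oxy}triisopropylsilane | COCOc1ccc2ccc(O[Si](C(C)C)(C(C)C)C(C)C)c(OC)c2c1-c1ccc(OC)c(OC)c1
F8 | step 12 | [4-(3,4-dimethoxyphenyl)-5-methoxy-3-(methoxymethoxy)-6-[(triisopropylsilyl)oxy]naphthalen-2-yl]lithium | COCOc1c([Li])cc2ccc(O[Si](C(C)C)(C(C)C)C(C)C)c(OC)c2c1-c1ccc(OC)c(OC)c1
F9 | step 12 | 4-(3,4-dimethoxyphenyl)-5-methoxy-3-(methoxymethoxy)-6-[(triisopropylsilyl)oxy]naphthalene-2-carbaldehyde | COCOc1c(C=O)cc2ccc(O[Si](C(C)C)(C(C)C)C(C)C)c(OC)c2c1-c1ccc(OC)c(OC)c1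
F10 | step 12 | 4-(3,4-dimethoxyphenyl)-6-hydroxy-5-methoxy-3-(methoxymethoxy)naphthalene-2-carbaldehyde | COCOc1c(C=O)cc2ccc(O)c(OC)c2c1-c1ccc(OC)c(OC)c1
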